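X in the ochre run rises along a nearly straight line, and that line is the tool for this flask.

| flask | Z | D | Q | J | remark | time |
|---|---|---|---|---|---|---|
| ochre | 0.40 M (fed, over 80 s) | 4 equiv | 0.45 equiv | 8 mM | run made earlier; the fed solution adds 0.20 times the starting volume |  |
| flask | 0.40 M (fed, over 80 s) | 4.00 equiv | 0.300 equiv | 8.00 mM | the fed solution adds 0.20 times the starting volume | 40 min |

- ochre (time / min: Z / %, X / %): 1.50: 97.9, 2.6; 3.00: 94.3, 5.8; 5.00: 90.7, 9.9; 6.00: 88.1, 11.7; 8.00: 83.9, 16.5; 10.0: 81.0, 19.5; 12.0: 76.9, 23.2

(readings scatter by 0.3 percentage points)

- amounts are per litre of the starting volume; all of the dose is in the solution fed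
- steps under discussion: Z + D + E -> X + 2 E; Z + D -> X + E; Q + E <-> G; D + J -> L
- no earlier run changes the charge of Q; that part of a forecast is a guess

* the species in which most of what was charged as Z, at 40 min sits (X / Z)
* the largest share itself, whichever of these holds it, in percent of the Z charged

Read the last row first. X stands at 23.2% after 12.0 min, so its mean rate is 0.0193 /min of the Z charged. Now the 6.00 min row: X is half of its last value at half the time, so you see no bend. One row strays: at 8.00 min, X lies 1 percentage point above the mean line, worth 0.534 min of reckoned time. Put the columns together: Z and X in the last row add up to 100%, so the Z lost appears as X.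

Each X brings one E, and Q takes E up as G. For the flask, with 0.300 equiv of Q, that gives 15.5 min: the buffer time, which is the Q charged over the mean rate of X, the induction period of this E-catalysed run. The ochre run's buffer time is 23.3 min, later than its last row. In the flask, the mean line carried to 40 min gives X 77.2%, but a straight line takes no account of Z running down. So let Z fall by equal factors in equal times, as in a pseudo-first-order step, starting from the ochre run's last row. X at 40 min is then 58.3%. That is my estimate without the E step, for which I read no rate from the ochre rows, and it puts X ahead of Z.

The forecast says X at 85%, in its words “X leads either way”.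

The flask gives X at 98.8%, with Z at 1.24%.

    Z + D + E → X + 2 E (k = 0.0170 /M²/s)
    Z + D → X + E (k = 3.00 × 10⁻⁴ /M/s)
    Q + E ⇌ G, settled at all times (K = 35000 /M)
    D + J → L (k = 0.410 /M/s)

At 20.0 min, Q in the flask stands at 0.0837% of its charge. From 15.5 min to 40 min, X gains a mean 0.0281 /min, faster than the earlier 0.0193 /min.

Now take the neighbour flask with 1.60 equiv of D, its other charges unchanged. Z + D goes with D, so the buffer time stretches to 38.8 min, against 40 min, and the mean line gives X 30.9%. Computed, that neighbour holds X 28.7%, Z 71.3%, and Q 4.99% of its charge at 40.0 min.

The data stem from a simulated flask with constants of no real substance; scatter was added.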